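**Plan**
- **Labels:** the norbornane is C1 (quaternary bridgehead), C2, C3 (CHOH), C4, C5, C6 (CH‑iPr) and C7 (bridge). Ring B is C1‑C2‑C8‑C9‑C10‑C11. Ring A is C8‑C9(Me)‑C12(Br)‑C13‑C14‑C15(Me,OH).
- **Enabling feature:** bridgehead C1 and its neighbour C2 are joined by the four‑atom chain C11‑C10‑C9‑C8. C3‑O is trans to C2‑C8, and the isopropyl group sits on C6 next to C1. This is the retron of a type‑1 intramolecular Diels–Alder reaction of a 1‑alkyl‑2‑isopropylcyclopentadiene with an (E)‑alkene that carries a hydroxyl surrogate.
- **Cuts:** C1‑C2 and C3‑C4 (cycloaddition), C9‑C10 (enolate allylation), C9‑Me, C8‑C2 (Rh 1,4‑addition), C15‑Me, C12‑Br (from C=O) and C3‑O (from C‑Si).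
- **Forward:** ring A is p‑benzoquinone monoketal (C12=O, C15 ketal), and three C‑C bonds are placed on it. The cyclopentadiene arrives masked as an s‑trans‑locked alkylidenecyclopentene. Acid unlocks it, 1,5‑H shifts scramble the tautomers, and only one tautomer can cycloadd, which closes ring B and both norbornane rings at once.
- **Stereochemistry:** C8 comes from the chiral Rh catalyst and C9 from anti alkylation. C1–C4 come from a chair‑like exo‑tether transition state plus the E geometry. C6 comes from exo hydrogenation, C12 from equatorial hydride then SN2 inversion, C15 from equatorial methyl delivery, and C3‑O from retentive C‑Si oxidation.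

Key step: step 9

Assumption: the sense of induction in step 5 is taken from the usual facial model for BINAP–Rh additions to cyclohex‑2‑enones ((R)‑ligand gives the configuration drawn). If it is opposite on the quinone monoketal, the (S)‑ligand is used and nothing else changes.

Step 1
Reactants: 1 2‑bromocyclopent‑2‑en‑1‑one
Product: 2 2‑isopropylcyclopent‑2‑en‑1‑one
Conditions: i‑PrZnBr, Pd(OAc)2 (cat.), CPhos (cat.), THF/toluene, 0 °C to rt
Reagents that add atoms: isopropylzinc bromide, CC(C)[Zn]Br
Why: Negishi coupling at the sp2 C–Br bond of an α‑bromoenone, in which the bulky biaryl phosphine should make reductive elimination faster than β‑hydride elimination so that the secondary alkyl group is transferred without isomerisation.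

Step 2
Reactants: 2 2‑isopropylcyclopent‑2‑en‑1‑one
Product: 3 rac‑1‑ethenyl‑2‑isopropylcyclopent‑2‑en‑1‑ol
Conditions: CH2=CHMgBr, THF, −78 to 0 °C; H2O
Reagents that add atoms: vinylmagnesium bromide, C=C[Mg]Br
Why: Uncatalysed Grignard 1,2‑addition to an α‑substituted cyclopentenone, whose new racemic carbinol centre is erased in step 3.

Step 3
Reactants: 3 rac‑1‑ethenyl‑2‑isopropylcyclopent‑2‑en‑1‑ol
Product: 4 5‑(2‑bromoethylidene)‑1‑isopropylcyclopent‑1‑ene (E drawn; E/Z mixture usable)
Conditions: PBr3 (0.4 equiv), pyridine (cat.), Et2O, −30 to 0 °C; used crude at once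
Reagents that add atoms: phosphorus tribromide, BrP(Br)Br
Why: Bromination with allylic transposition (tertiary vinyl carbinol to primary allylic bromide) should give the conjugated primary dienyl bromide, and its alkene geometry is irrelevant because C11=C1 is destroyed in step 9.

Step 4
Reactants: 5 ethynyl(dimethyl)phenylsilane
Product: 6 (E)‑2‑[2‑(dimethylphenylsilyl)ethenyl]‑4,4,5,5‑tetramethyl‑1,3,2‑dioxaborolane
Conditions: HBpin, Cp2ZrHCl (cat.), Et3N (cat.), neat, 60 °C
Reagents that add atoms: pinacolborane, [H]B1OC(C)(C)C(C)(C)O1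
Why: Zirconocene‑hydride‑catalysed syn hydroboration of a terminal alkyne places boron on the unhindered terminal carbon and fixes the E geometry.

Step 5
Reactants: 7 1,4‑dioxaspiro[4.5]deca‑6,9‑dien‑8‑one (p‑benzoquinone mono ethylene ketal); 6 (E)‑silylvinyl boronate
Product: 8 ring‑A enone (C12=O; C13=C14; C15 ketal; C9H2; C8 (R) bearing (E)‑CH=CH‑SiMe2Ph)
Conditions: Rh(acac)(C2H4)2 (cat.), (R)‑BINAP (cat.), dioxane/H2O 10:1, 60 °C; slight excess of 7
Reagents that add atoms: none
Why: Rhodium‑catalysed asymmetric 1,4‑addition of an alkenylboron reagent (Hayashi–Miyaura reaction) desymmetrises the prochiral dienone, since carbo‑rhodation of one enantiotopic enone face under ligand control sets C8 and the more hindered mono‑adduct should react more slowly than 7.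

Step 6
Reactants: 8 ring‑A enone
Product: 9 9‑methyl enone (9‑Me trans to the C8 alkenyl group)
Conditions: LDA, THF, −78 °C; MeI, −78 to −30 °C
Reagents that add atoms: iodomethane, CI
Why: Kinetic α'‑enolisation can occur only at C9 because C15 bears no hydrogen, the enolate alkylation should occur anti to the C8 substituent, and the C9 configuration is irrelevant since the centre is re‑enolised in step 7.

Step 7
Reactants: 9 9‑methyl enone; 4 dienyl bromide
Product: 10 C9‑quaternary enone (C10 chain trans and 9‑Me cis to the C8 alkenyl group)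
Conditions: LDA, THF/DMPU, −78 °C; 4, −78 to −20 °C
Reagents that add atoms: none
Why: In the fully substituted C9 enolate, allylic strain places the C8 alkenyl group pseudo‑axial, so the reactive primary allylic bromide should be attacked (SN2 enolate alkylation) on the opposite face, which sets quaternary C9.

Step 8
Reactants: 10 C9‑quaternary enone
Product: 11 saturated C12 ketone carrying the masked cyclopentadiene and the (E)‑vinylsilane
Conditions: L‑Selectride (1.05 equiv), THF, −78 °C; H2O
Reagents that add atoms: none
Why: Conjugate reduction of a β‑unsubstituted cyclohexenone whose carbonyl is screened by quaternary C9 removes the only activated π‑bond that could compete as a dienophile in step 9, while the isolated diene and the vinylsilane are inert.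

Step 9
Reactants: 11 saturated C12 ketone
Product: 15 tetracyclic C5=C6 norbornene (C12 ketone; C15 ketal; C8 on C2 exo; SiMe2Ph on C3 endo), via 2‑alkyl‑3‑isopropylcyclopenta‑1,3‑diene tautomer 12 (not isolated), via 2‑alkyl‑1‑isopropylcyclopenta‑1,3‑diene tautomer 13 (not isolated), via 1‑alkyl‑2‑isopropylcyclopenta‑1,3‑diene tautomer 14 (not isolated)
Conditions: CSA (5 mol %), o‑xylene, 40 °C; then 2,4,6‑collidine (10 mol %), BHT, dilution to 2 mM, 170 °C (sealed tube)
Reagents that add atoms: none
Why: Catalytic acid protonates the exocyclic carbon C11 of either alkene isomer of 11 to a C1‑C6‑C5 allyl cation that loses H from C7 or C4, so the s‑trans‑locked, Diels–Alder‑silent diene becomes cyclopentadienes 12–14, which interconvert by suprafacial 1,5‑H shifts (both events are standard in the preparation of alkylcyclopentadienes from cyclopentenols). Only 14 carries the tether on a diene terminus and can undergo the type‑1 intramolecular Diels–Alder reaction (closest known type: thermal cyclisation of equilibrating ω‑alkenylcyclopentadienes through the 1‑substituted tautomer), whereas 12 and 13 could give only anti‑Bredt bridged adducts and are drained through 14 in a Curtin–Hammett funnel. Bond C1‑C2 closes ring B in the fused mode through a chair‑like six‑membered tether, and bond C3‑C4 turns the five‑membered ring into the bicyclo[2.2.1]heptene. C2 and C3 keep the trans relation of the (E)‑alkene and C1/C4 arise by suprafacial addition, so with the tether exo the silyl group is endo. The absolute sense follows from C8/C9, because both arms are equatorial on ring A (9‑Me axial) and only the chair tether with H2 anti to H8 lets the termini meet, while the endo‑tether alternative needs a wider C11‑C1‑C2‑C8 torsion and drives ring A into the C6 isopropyl group. The step needs tautomer selectivity and periselectivity (secured as above), intra‑ over intermolecular reaction (secured by high dilution, by dimerisation that is reversible at this temperature, and by buffered slow release from residual 11), and chemoselectivity (secured by removal of C13=C14 in step 8).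

Step 10
Reactants: 15 tetracyclic norbornene
Product: 16 saturated tetracyclic ketone (6‑endo‑isopropyl)
Conditions: H2 (3 atm), Pd/C, EtOAc, rt
Reagents that add atoms: none
Why: Heterogeneous hydrogenation of the strained trisubstituted norbornene from its exo face, since the endo face is closed by the C2‑C3 bridge and its silyl group, pushes the isopropyl group endo and sets C6.

Step 11
Reactants: 16 saturated tetracyclic ketone
Product: 17 axial C12 alcohol (OH anti to 9‑Me)
Conditions: L‑Selectride, THF, −78 to 0 °C; H2O
Reagents that add atoms: none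
Why: The bulky hydride should attack C12=O along the equatorial trajectory, away from the axial hydrogens at C8 and C14 as in 4,4‑dimethyl‑3‑keto terpenoids, and so give the axial alcohol.

Step 12
Reactants: 17 axial C12 alcohol
Product: 18 equatorial C12 bromide (C15 ketal)
Conditions: PPh3, CBr4, toluene, 80 °C
Reagents that add atoms: tetrabromomethane, BrC(Br)(Br)Br
Why: In the Appel reaction the axial oxyphosphonium ion is displaced by bromide with inversion to the equatorial bromide, and because C15 is still masked neither diol selectivity nor transannular ether formation can interfere.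

Step 13
Reactants: 18 equatorial C12 bromide
Product: 19 bromo C15 ketone
Conditions: 1 M HCl, THF, 40 °C
Reagents that add atoms: water, O
Why: Acid hydrolysis of the dioxolane is tolerated by the alkyl bromide and the alkylsilane, and C8, now α to the ketone, already has the more stable trans‑fused arrangement.

Step 14
Reactants: 19 bromo C15 ketone
Product: 20 bromo tertiary alcohol (15‑Me equatorial; 15‑OH axial, syn to 9‑Me)
Conditions: MeLi, CeCl3, THF, −78 to −20 °C; H2O
Reagents that add atoms: methyllithium, [Li]C
Why: In this organocerium 1,2‑addition the low basicity limits enolisation and spares the hindered equatorial bromide (which has no anti‑periplanar hydrogen), and since the axial face of C15=O is blocked by the 1,3‑diaxial 9‑methyl group, methyl should enter equatorially.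

Step 15
Reactants: 20 bromo tertiary alcohol
Product: 21 target CNP0295684.1
Conditions: KBr, AcOOH, NaOAc, AcOH, 0 °C to rt
Reagents that add atoms: peracetic acid, CC(=O)OO
Why: In the Fleming–Tamao oxidation, ipso‑bromodesilylation of the phenyl group activates silicon and the peracid then induces the 1,2‑shift of C3 from Si to O with retention, so the endo C‑Si bond becomes the endo C3‑OH.

**Compound list**
1 | 2‑bromocyclopent‑2‑en‑1‑one | O=C1CCC=C1Br | starting material
2 | 2‑isopropylcyclopent‑2‑en‑1‑one | CC(C)C1=CCCC1=O | intermediate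
3 | rac‑1‑ethenyl‑2‑isopropylcyclopent‑2‑en‑1‑ol | C=CC1(O)CCC=C1C(C)C | intermediate
4 | 5‑[(E)‑2‑bromoethylidene]‑1‑isopropylcyclopent‑1‑ene | BrC/C=C1\CCC=C1C(C)C | intermediate
5 | ethynyl(dimethyl)phenylsilane | C#C[Si](C)(C)c1ccccc1 | starting material
6 | (E)‑2‑[2‑(dimethylphenylsilyl)ethenyl]‑4,4,5,5‑tetramethyl‑1,3,2‑dioxaborolane | C[Si](C)(c1ccccc1)/C=C/B1OC(C)(C)C(C)(C)O1 | intermediate
7 | 1,4‑dioxaspiro[4.5]deca‑6,9‑dien‑8‑one | O=C1C=CC2(OCCO2)C=C1 | starting material
8 | (10R)‑10‑[(E)‑2‑(dimethylphenylsilyl)ethenyl]‑1,4‑dioxaspiro[4.5]dec‑6‑en‑8‑one | C1C(=O)C=CC2(OCCO2)[C@H]1/C=C/[Si](C)(C)c1ccccc1 | intermediate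
9 | 9‑methyl derivative of 8 (Me trans to alkenyl) | C[C@@H]1C(=O)C=CC2(OCCO2)[C@H]1/C=C/[Si](C)(C)c1ccccc1 | intermediate
10 | C9‑quaternary enone (Me cis, dienyl chain trans to alkenyl) | CC(C)C1=CCC/C1=C\C[C@]2(C)C(=O)C=CC3(OCCO3)[C@H]2/C=C/[Si](C)(C)c1ccccc1 | intermediate
11 | 13,14‑dihydro derivative of 10 | CC(C)C1=CCC/C1=C\C[C@]2(C)C(=O)CCC3(OCCO3)[C@H]2/C=C/[Si](C)(C)c1ccccc1 | intermediate
12 | 2‑alkyl‑3‑isopropylcyclopenta‑1,3‑diene tautomer (sp3 C4) | CC(C)C1=CCC=C1CC[C@]2(C)C(=O)CCC3(OCCO3)[C@H]2/C=C/[Si](C)(C)c1ccccc1 | intermediate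
13 | 2‑alkyl‑1‑isopropylcyclopenta‑1,3‑diene tautomer (sp3 C5) | CC(C)C1=C(CC[C@]2(C)C(=O)CCC3(OCCO3)[C@H]2/C=C/[Si](C)(C)c2ccccc2)C=CC1 | intermediate
14 | 1‑alkyl‑2‑isopropylcyclopenta‑1,3‑diene tautomer (sp3 C7; reactive) | CC(C)C1=C(CC[C@]2(C)C(=O)CCC3(OCCO3)[C@H]2/C=C/[Si](C)(C)c2ccccc2)CC=C1 | intermediate
15 | tetracyclic norbornene cycloadduct | CC(C)C1=C[C@H]2C[C@@]13CC[C@]1(C)C(=O)CCC4(OCCO4)[C@H]1[C@@H]3[C@H]2[Si](C)(C)c1ccccc1 | intermediate
16 | saturated tetracyclic ketone, 6‑endo‑iPr | CC(C)[C@@H]1C[C@H]2C[C@@]13CC[C@]1(C)C(=O)CCC4(OCCO4)[C@H]1[C@@H]3[C@H]2[Si](C)(C)c1ccccc1 | intermediate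
17 | axial C12 alcohol | CC(C)[C@@H]1C[C@H]2C[C@@]13CC[C@]1(C)[C@H](O)CCC4(OCCO4)[C@H]1[C@@H]3[C@H]2[Si](C)(C)c1ccccc1 | intermediate
18 | equatorial C12 bromide, C15 ketal | CC(C)[C@@H]1C[C@H]2C[C@@]13CC[C@]1(C)[C@@H](Br)CCC4(OCCO4)[C@H]1[C@@H]3[C@H]2[Si](C)(C)c1ccccc1 | intermediate
19 | bromo C15 ketone | CC(C)[C@@H]1C[C@H]2C[C@@]13CC[C@]1(C)[C@@H](Br)CCC(=O)[C@H]1[C@@H]3[C@H]2[Si](C)(C)c1ccccc1 | intermediate
20 | bromo tertiary alcohol, 3‑endo‑SiMe2Ph | CC(C)[C@@H]1C[C@H]2C[C@@]13CC[C@]1(C)[C@@H](Br)CC[C@@](C)(O)[C@H]1[C@@H]3[C@H]2[Si](C)(C)c1ccccc1 | intermediate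
21 | CNP0295684.1 | CC(C)[C@@H]1C[C@H]2C[C@@]13CC[C@]1(C)[C@@H](Br)CC[C@@](C)(O)[C@H]1[C@@H]3[C@H]2O | target

**Count**
Total steps: 15. The longest linear sequence is 12 steps (steps 1–3 then 7–15, or equally steps 4–15).

**Steps most likely to fail**

**Step 9.**
- *Risk:* cationic oligomerisation or protodesilylation may occur during the acid phase. The cycloaddition of the unactivated vinylsilane may also be too slow to outrun dimerisation of the free cyclopentadiene.
- *Fallback:* a stoichiometric addition–elimination replaces the acid equilibrium.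
  - From 11, one equivalent of dry HCl (Et2O, −78 °C) is added across the diene. This gives the tertiary allylic chloride F1 (Cl on C1, C11 now CH2, epimers at C1).
  - The acid‑free F1 is fed by syringe pump into o‑dichlorobenzene at 170 °C that contains 2,4,6‑collidine.
  - Thermal dehydrochlorination releases 12 and 14 at a very low stationary concentration, and the route is rejoined at 14 on its way to 15.

**Step 12.**
- *Risk:* the neopentyl axial oxyphosphonium ion may undergo E2 loss towards C13 or a 1,2‑shift of the anti‑periplanar 9‑methyl group instead of substitution.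
- *Fallback:* a discrete, small super‑leaving group is made and then displaced by unsolvated bromide.
  - From 17, ClCH2SO2Cl and pyridine give the chloromethanesulfonate F2.
  - LiBr in DMPU/toluene at 60 °C displaces it with inversion and returns to 18.

**Step 14.**
- *Risk:* enolisation or simple non‑addition may occur at the C15 ketone, which is screened by the 9‑methyl group on one face and by C3‑H on the other.
- *Fallback:* a non‑basic carbonyl olefination is followed by an anti Markovnikov‑type hydration.
  - From 19, Petasis methylenation (Cp2TiMe2, toluene, 70 °C) gives the exocyclic alkene F3.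
  - Oxymercuration (Hg(OAc)2, THF/H2O) should place mercury on the open equatorial face and water anti to it, giving the axial carbinol organomercurial F4.
  - NaBH4/NaOH demercuration returns to 20.

Further compounds
F1 | step 9 | tertiary allylic chloride (HCl adduct of 11, C1 epimers) | CC(C)C1=CCCC1(Cl)CC[C@]2(C)C(=O)CCC3(OCCO3)[C@H]2/C=C/[Si](C)(C)c1ccccc1
F2 | step 12 | axial C12 chloromethanesulfonate of 17 | CC(C)[C@@H]1C[C@H]2C[C@@]13CC[C@]1(C)[C@H](OS(=O)(=O)CCl)CCC4(OCCO4)[C@H]1[C@@H]3[C@H]2[Si](C)(C)c1ccccc1
F3 | step 14 | C15 exocyclic methylene compound | CC(C)[C@@H]1C[C@H]2C[C@@]13CC[C@]1(C)[C@@H](Br)CCC(=C)[C@H]1[C@@H]3[C@H]2[Si](C)(C)c1ccccc1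
F4 | step 14 | C15 axial carbinol with equatorial CH2HgOAc | CC(C)[C@@H]1C[C@H]2C[C@@]13CC[C@]1(C)[C@@H](Br)CC[C@@](C[Hg]OC(C)=O)(O)[C@H]1[C@@H]3[C@H]2[Si](C)(C)c1ccccc1
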